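**Numbering used throughout**

1 3-hydroxy-4,5-dimethoxybenzaldehyde · 2 its 2-bromo derivative · 3 benzyl ether of 2 · 4 benzylic alcohol · 5 benzylic bromide · 6 2,3-dimethoxyphenol · 7 2,3-dimethoxy-1,4-benzoquinone · 8 2,3-dimethoxyhydroquinone · 9 its bis(benzyl) ether · 10 bromide of 9 · 11 diethyl malonate · 12 ring B arylmalonate · 13 benzylated arylmalonate · 14 prochiral diol · 15 (S)-3-(hydroxymethyl)chroman · 16 (R)-aldehyde · 17 (S)-tribenzyl isoflavan · 18 (S)-hydroquinone triol · 19 target.

## Analysis of the target

The target is an isoflavan quinone: benzene ring A and the oxygen heterocycle ring C form a chroman, and C3 of ring C carries ring B, a 2,3-dimethoxy-1,4-benzoquinone. Ring A has methoxy groups at C6 and C7 and a free hydroxyl at C8 beside the ring oxygen O1, so both carbocycles are tetra-oxygenated and easily oxidised. The only stereocentre is C3, a tertiary C–H between the methylene groups C2 and C4. It is (S) (C2 > quinone carbon > C4 > H), and there is no second stereocentre to relate it to or to steer it. The quinone is the sensitive group: it is an electrophile and an oxidant, its methoxy groups are vinylogous esters, and base could tautomerise it through C3–H to a quinone methide and erase the stereocentre, so it has to appear last. Three oxygens (C8–OH and the two quinone oxygens) must be told apart from four methyl ethers, and the unveiling of the quinone must leave ring A alone. The difficulty is therefore an isolated stereocentre with no neighbouring functional group to set it. The route rests on two features: O1–C8a is an aryl alkyl ether bond that a metal can forge from an alcohol and an aryl bromide, and C3 becomes prochiral, with two enantiotopic CH2OH arms, once its hydrogen is temporarily replaced by a second hydroxymethyl group.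

## Retrosynthetic reasoning

**Quinone and phenol last (19 ⇒ 18 ⇒ 17).** No skeletal bond is cut. The quinone is traced back to hydroquinone 18, and the three hydroxyls of 18 to the benzyl ethers of 17. Benzyl on the oxygens that must end free and methyl on those that stay lets one hydrogenolysis do the whole differentiation. A mild oxidant then acts only on the hydroquinone of ring B, not on the monophenol of ring A.

**One carbon added at C3 (17 ⇒ 16 ⇒ 15).** The C3–H bond is traced back to a C3–CHO bond in 16 and this to the hydroxymethyl group of 15. Nothing else at C3 can be changed without touching ring C or ring B. The gain is that C3 becomes a quaternary carbon bearing two CH2–O arms, one of which is C2. The forward reaction has to remove the formyl carbon with retention, which a rhodium-mediated decarbonylation of a non-enolisable aldehyde does.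

**O1–C8a (15 ⇒ 14).** Cutting the aryl ether bond of ring C leads to diol 14, which has a bromine at C8a. Compound 14 is achiral, and its two hydroxymethyl groups are enantiotopic. The cut is made here and not at O1–C2, because a desymmetrising closure at the sp3 carbon would need a phenol at C8a and selective activation of one of two alcohols, for which no comparably developed catalytic method exists. A C–C cut in ring C would leave the stereochemical problem unsolved. The forward step must couple one arm with a hindered, electron-rich aryl bromide and choose between the arms by catalyst control.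

**C3–C4 and the two arms (14 ⇒ 13 ⇒ 12 + 5).** The diol is the reduction product of malonate 13. Cutting C3–C4 of 13 gives arylmalonate 12 and benzylic bromide 5. A malonate is the simplest way to place two identical one-carbon arms on one carbon, and its alkylation builds the quaternary centre without any stereochemical issue.

**C3–C1′ (12 ⇒ 10 + 11; 10 ⇒ 9 ⇒ 8 ⇒ 7 ⇒ 6).** The aryl–carbon bond of 12 is cut to aryl bromide 10 and malonate 11, joined forward by palladium-catalysed enolate arylation. Bromide 10 comes from the C2-symmetric bis(benzyl) ether 9, in which both free positions are equivalent, so the bromination has only one outcome. Compound 9 comes from quinone 7 through hydroquinone 8, and 7 from phenol 6 by para-oxidation.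

**Ring A fragment (5 ⇒ 4 ⇒ 3 ⇒ 2 ⇒ 1).** Aldehyde 1 already has the full oxygen pattern of ring A and the carbon that becomes C4. The bromine that marks the future C8a must enter ortho to the phenol and to the formyl group. The free phenol of 1 is used to direct it there before it is benzylated.

## Alternatives that were turned down

**Alternative 1: pterocarpan by quinone–chromene annulation, then ring opening.**
- Disconnection: C3–C1′ and, temporarily, a bond from C4 to the ring B oxygen.
- Forward key step: quinone 7, bound to a chiral titanium Lewis acid (TiCl2(OiPr)2 with a TADDOL-type diol, tetravalent titanium), is attacked at its free carbon by C3 of 8-(benzyloxy)-6,7-dimethoxy-2H-chromene A2. The C4 cation is then trapped by the quinone oxygen to give the cis-pterocarpan (6aS,11aS)-4-(benzyloxy)-2,3,9,10-tetramethoxy-6a,11a-dihydro-6H-benzofuro[3,2-c]chromen-8-ol A1. Hydrogenolysis of the benzylic C–O bond and of the benzyl ether, then oxidation, would finish the synthesis.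
- For: it is by far the shortest and most convergent plan. Ring B arrives from 7 at the right oxidation level without protecting groups, and the C4 cation is well stabilised by the C7 methoxy group.
- Against: the asymmetric variant needs the chiral titanium reagent in stoichiometric amount or more. Its selectivity depends on two-point binding of the quinone, and [2+2] adducts compete. An electron-rich chromene next to an oxidising quinone and a strong Lewis acid invites electron-transfer side reactions. The acidic or reductive opening of the benzylic C–O bond can lose a proton from C3 to an isoflavene, which would destroy the only stereocentre that matters.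
- Comparison: Alternative 1 is clearly stronger on step economy. The chosen route offers in its place a catalytic enantioselective step and a quaternary intermediate that cannot epimerise, whose enantiomeric purity can be checked and raised before the extra carbon is removed.

**Alternative 2: conjunctive three-component coupling on a vinylboron ate complex.**
- Disconnection: C3–C1′ and C4–C4a across a two-carbon unit, with O1–C2 made later.
- Forward key step: 4,4,5,5-tetramethyl-2-vinyl-1,3,2-dioxaborolane A6 and [2,5-bis(benzyloxy)-3,4-dimethoxyphenyl]magnesium bromide A4 (from 10) form an ate complex. Pd(OAc)2 with a MandyPhos-type bisphosphine and NaOTf then couples it with 3-(benzyloxy)-1-bromo-4,5-dimethoxy-2-(methoxymethoxy)benzene A5 under 1,2-migration of ring B, giving 2-{(1S)-2-[3-(benzyloxy)-4,5-dimethoxy-2-(methoxymethoxy)phenyl]-1-[2,5-bis(benzyloxy)-3,4-dimethoxyphenyl]ethyl}-4,4,5,5-tetramethyl-1,3,2-dioxaborolane A3. Matteson homologation, oxidation, acetal removal and Mitsunobu closure of O1–C2 would follow.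
- For: the step is catalytic and usually highly enantioselective. It makes C3 directly as a tertiary centre, so no carbon has to be excised, and the later steps are stereospecific.
- Against: the migrating aryl group carries an ortho benzyloxy group, and the electrophile is an ortho-substituted, very electron-rich bromide, so both partners lie at the edge of what this coupling tolerates. The secondary benzylic boronic ester A3 sits between two bulky arenes, so homologation may be slow and protodeboronation is a risk. C2 and ring C still cost four further operations, and two orthogonal phenol protecting groups are needed on ring A.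
- Comparison: Alternative 2 is probably as strong or stronger in expected enantioselectivity and in setting C3–H directly, at a similar step count. The chosen route offers instead a stereodefining step that is intramolecular, needs no organometallic reagent of a polyoxygenated arene, and closes ring C in the same operation, with only classical chemistry before it.

**Alternative 3: ring A ortho-quinone methide plus a chiral enamine.**
- Disconnection: C3–C4 and O1–C2, a formal [4+2].
- Forward key step: base releases the ortho-quinone methide from 2-(benzyloxy)-3,4-dimethoxy-6-[(4-methylbenzenesulfonyl)methyl]phenol A8. The enamine of 2-[2,5-bis(benzyloxy)-3,4-dimethoxyphenyl]acetaldehyde A9 with a diarylprolinol silyl ether adds to it, and hemiacetal formation gives (3S)-8-(benzyloxy)-3-[2,5-bis(benzyloxy)-3,4-dimethoxyphenyl]-6,7-dimethoxychroman-2-ol A7 as a mixture of anomers. Ionic reduction of the lactol, hydrogenolysis and oxidation would complete the synthesis.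
- For: two bonds and ring C form in one organocatalytic step, C3–H is set directly, and the route is short.
- Against: in A7 the stereocentre is α to a masked aldehyde and benzylic to an electron-rich arene. Ring–chain tautomerism exposes an α-aryl aldehyde that enolises easily, under the base that frees the quinone methide and under the amine catalyst. Arylacetaldehydes are poor enamine partners because they self-condense and give weakly nucleophilic conjugated enamines. A quinone methide with three oxygen donors is a weak electrophile. The lactol reduction passes through an oxocarbenium ion that can lose the C3 proton.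
- Comparison: Alternative 3 is stronger on step economy and bond-forming efficiency. The chosen route offers a stereocentre that is quaternary, and so configurationally fixed, from its creation until the decarbonylation, and thereafter has no acidifying neighbour until the final oxidation.

Key step: step 11

Remark on the chemistry (assumption): which enantiomer of the diamine ligand leads to (S)-15 cannot be derived with confidence for this substrate. The route is written with the (1R,2R) ligand, and the (1S,2S) ligand is to be used if a trial shows the opposite sense.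

## Route

Step 1
Reactants: 1 3-hydroxy-4,5-dimethoxybenzaldehyde
Product: 2 2-bromo-3-hydroxy-4,5-dimethoxybenzaldehyde
Conditions: NBS (1.0 equiv), i-Pr2NH (10 mol %), CH2Cl2, 0 °C
Reagents that add atoms: N-bromosuccinimide, O=C1CCC(=O)N1Br
Why: Amine-mediated ortho-selective electrophilic bromination of a phenol: the N-bromoamine formed in situ is held by the phenolic OH and delivers bromine to the only free ortho position, C2, between OH and CHO, the site also attacked in isovanillin-type phenols. The position of the bromine is to be confirmed by an NOE between the remaining aromatic proton and the C5 methoxy group.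

Step 2
Reactants: 2 2-bromo-3-hydroxy-4,5-dimethoxybenzaldehyde
Product: 3 3-(benzyloxy)-2-bromo-4,5-dimethoxybenzaldehyde
Conditions: BnBr, K2CO3, DMF, 50 °C
Reagents that add atoms: benzyl bromide, BrCc1ccccc1
Why: Williamson ether synthesis on an acidic ortho-bromophenol; the aldehyde and aryl bromide are inert to K2CO3.

Step 3
Reactants: 3 3-(benzyloxy)-2-bromo-4,5-dimethoxybenzaldehyde
Product: 4 [3-(benzyloxy)-2-bromo-4,5-dimethoxyphenyl]methanol
Conditions: NaBH4, MeOH/THF, 0 °C
Reagents that add atoms: none
Why: Hydride reduction of an aryl aldehyde; NaBH4 does not touch the aryl bromide or the ethers.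

Step 4
Reactants: 4 [3-(benzyloxy)-2-bromo-4,5-dimethoxyphenyl]methanol
Product: 5 3-(benzyloxy)-2-bromo-1-(bromomethyl)-4,5-dimethoxybenzene
Conditions: PBr3 (0.4 equiv), CH2Cl2, 0 °C; used at once
Reagents that add atoms: phosphorus tribromide, BrP(Br)Br
Why: Conversion of a benzylic alcohol into the bromide through its phosphite ester (SN2). The para methoxy group makes the bromide reactive, so it is not stored.

Step 5
Reactants: 6 2,3-dimethoxyphenol
Product: 7 2,3-dimethoxy-1,4-benzoquinone
Conditions: ON(SO3K)2 (2.2 equiv), KH2PO4, H2O/acetone, 0 °C → rt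
Reagents that add atoms: potassium nitrosodisulfonate, [K+].[K+].[O]N(S(=O)(=O)[O-])S(=O)(=O)[O-]
Why: Teuber oxidation: the phenoxyl radical is trapped at the free para position by a second nitroxyl radical and collapses to the para-quinone, placing the fourth oxygen of ring B without ambiguity.

Step 6
Reactants: 7 2,3-dimethoxy-1,4-benzoquinone
Product: 9 1,4-bis(benzyloxy)-2,3-dimethoxybenzene, via 2,3-dimethoxybenzene-1,4-diol 8 (not isolated)
Conditions: Na2S2O4, THF/H2O, rt; then KOH, Bu4NBr (cat.), BnBr, rt → 50 °C, under N2
Reagents that add atoms: benzyl bromide, BrCc1ccccc1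
Why: One-pot reductive alkylation of a quinone: dithionite reduction gives the air-sensitive hydroquinone, which is benzylated twice under phase-transfer Williamson conditions before it can reoxidise.

Step 7
Reactants: 9 1,4-bis(benzyloxy)-2,3-dimethoxybenzene
Product: 10 1,4-bis(benzyloxy)-5-bromo-2,3-dimethoxybenzene
Conditions: NBS (1.0 equiv), MeCN, 0 °C → rt, dark
Reagents that add atoms: N-bromosuccinimide, O=C1CCC(=O)N1Br
Why: Electrophilic aromatic bromination of a tetra-alkoxybenzene whose two free positions are equivalent by symmetry, so only one monobromide can form. The first bromine deactivates the ring against a second.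

Step 8
Reactants: 10 1,4-bis(benzyloxy)-5-bromo-2,3-dimethoxybenzene; 11 diethyl malonate
Product: 12 diethyl 2-[2,5-bis(benzyloxy)-3,4-dimethoxyphenyl]propanedioate
Conditions: Pd(dba)2 (2 mol %), P(t-Bu)3 (4 mol %), K3PO4, toluene, 80 °C
Reagents that add atoms: none
Why: Palladium-catalysed α-arylation of a malonate enolate (oxidative addition to zerovalent palladium, enolate binding, C–C reductive elimination). The bulky electron-rich phosphine is the ligand type that handles electron-rich, ortho-substituted aryl bromides, and the acidic product stays as its enolate, so no second arylation follows.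

Step 9
Reactants: 12 diethyl 2-[2,5-bis(benzyloxy)-3,4-dimethoxyphenyl]propanedioate; 5 3-(benzyloxy)-2-bromo-1-(bromomethyl)-4,5-dimethoxybenzene
Product: 13 diethyl 2-{[3-(benzyloxy)-2-bromo-4,5-dimethoxyphenyl]methyl}-2-[2,5-bis(benzyloxy)-3,4-dimethoxyphenyl]propanedioate
Conditions: NaH, DMF, 0 °C → rt
Reagents that add atoms: none
Why: Malonic ester alkylation (SN2) of a stabilised tertiary carbanion with a reactive benzylic bromide, which forms C3–C4 and the quaternary carbon. The aryl bromide is inert under these conditions.

Step 10
Reactants: 13 diethyl 2-{[3-(benzyloxy)-2-bromo-4,5-dimethoxyphenyl]methyl}-2-[2,5-bis(benzyloxy)-3,4-dimethoxyphenyl]propanedioate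
Product: 14 2-{[3-(benzyloxy)-2-bromo-4,5-dimethoxyphenyl]methyl}-2-[2,5-bis(benzyloxy)-3,4-dimethoxyphenyl]propane-1,3-diol
Conditions: LiAlH4, THF, 0 °C → rt
Reagents that add atoms: none
Why: Hydride reduction of a non-enolisable disubstituted malonate to the 2,2-disubstituted propane-1,3-diol. At or below room temperature the aryl bromide should survive.

Step 11
Reactants: 14 2-{[3-(benzyloxy)-2-bromo-4,5-dimethoxyphenyl]methyl}-2-[2,5-bis(benzyloxy)-3,4-dimethoxyphenyl]propane-1,3-diol
Product: 15 [(3S)-8-(benzyloxy)-3-[2,5-bis(benzyloxy)-3,4-dimethoxyphenyl]-6,7-dimethoxy-3,4-dihydro-2H-chromen-3-yl]methanol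
Conditions: CuI (10 mol %), (1R,2R)-N,N'-dimethylcyclohexane-1,2-diamine (20 mol %), Cs2CO3 (2 equiv), MeCN, 60 °C, under Ar
Reagents that add atoms: none
Why: This is an Ullmann-type intramolecular etherification run as an enantioselective desymmetrisation; the closest known reaction type is the copper/chiral diamine C–O coupling that turns 2-(2-halobenzyl)propane-1,3-diols into 3-(hydroxymethyl)chromans, including 2-aryl cases with a quaternary centre. Cs2CO3 and the diamine-bound copper convert one hydroxymethyl group into a copper alkoxide (monovalent copper), which activates the C8a–Br bond (oxidative addition to trivalent copper) and forms O1–C8a by reductive elimination. Ring C closes as a six-membered ring by formal 6-exo attack of the alkoxide oxygen on C8a within a copper chelate that holds both the oxygen and the aryl carbon. The two diastereomeric copper alkoxides exchange quickly, so the configuration at the new quaternary stereocentre C3 is decided by which of them activates the bromide faster, that is, by catalyst control from the chiral diamine, which has to tell ring B from the spectator hydroxymethyl group in the forming ring. The only selectivity needed is between the enantiotopic arms: the molecule has a single aryl halide, so the remaining hydroxyl has no partner after closure, and ring B carries no halide. Benzyl and methyl ethers and the free primary alcohol are inert to CuI and Cs2CO3. The bromide is flanked by the C8 benzyloxy group and the benzylic CH2, which is the demanding feature of the substrate and the reason for the raised temperature. The (S) product is the one required (C2 > CH2OH > ring B > C4).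

Step 12
Reactants: 15 [(3S)-8-(benzyloxy)-3-[2,5-bis(benzyloxy)-3,4-dimethoxyphenyl]-6,7-dimethoxy-3,4-dihydro-2H-chromen-3-yl]methanol
Product: 16 (3R)-8-(benzyloxy)-3-[2,5-bis(benzyloxy)-3,4-dimethoxyphenyl]-6,7-dimethoxy-3,4-dihydro-2H-chromene-3-carbaldehyde
Conditions: Dess–Martin periodinane, CH2Cl2, 0 °C → rt
Reagents that add atoms: none
Why: Dess–Martin oxidation of a neopentyl primary alcohol to an aldehyde that has no α-hydrogen and so cannot epimerise. The descriptor changes from S to R only because CHO outranks C2.

Step 13
Reactants: 16 (3R)-8-(benzyloxy)-3-[2,5-bis(benzyloxy)-3,4-dimethoxyphenyl]-6,7-dimethoxy-3,4-dihydro-2H-chromene-3-carbaldehyde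
Product: 17 (3S)-8-(benzyloxy)-3-[2,5-bis(benzyloxy)-3,4-dimethoxyphenyl]-6,7-dimethoxy-3,4-dihydro-2H-chromene
Conditions: RhCl(PPh3)3 (1.1 equiv), PhCN, 130 °C, under Ar
Reagents that add atoms: none
Why: Tsuji–Wilkinson decarbonylation: oxidative addition of the formyl C–H bond (monovalent to trivalent rhodium), migration of the C3 alkyl group from CO to rhodium and C–H reductive elimination all occur with retention, as is known for α-aryl α-quaternary aldehydes. The hydrogen therefore takes the place of the formyl group, and the centre set in step 11 becomes (S)-C3–H (H now ranks last). Stoichiometric rhodium avoids the higher temperature that catalytic turnover would need.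

Step 14
Reactants: 17 (3S)-8-(benzyloxy)-3-[2,5-bis(benzyloxy)-3,4-dimethoxyphenyl]-6,7-dimethoxy-3,4-dihydro-2H-chromene
Product: 18 2-[(3S)-8-hydroxy-6,7-dimethoxy-3,4-dihydro-2H-chromen-3-yl]-5,6-dimethoxybenzene-1,4-diol
Conditions: H2 (1 atm), 10 % Pd/C, EtOAc/MeOH, rt; filtered and concentrated under Ar
Reagents that add atoms: none
Why: Hydrogenolysis of three aryl benzyl ethers. The chroman has no other benzylic C–O bond, the methyl ethers are inert, and C3–H is not acidic here.

Step 15
Reactants: 18 2-[(3S)-8-hydroxy-6,7-dimethoxy-3,4-dihydro-2H-chromen-3-yl]-5,6-dimethoxybenzene-1,4-diol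
Product: 19 5-[(3S)-8-hydroxy-6,7-dimethoxy-3,4-dihydro-2H-chromen-3-yl]-2,3-dimethoxycyclohexa-2,5-diene-1,4-dione
Conditions: Ag2O (2 equiv), MgSO4, Et2O, rt, short contact time
Reagents that add atoms: none
Why: Two-electron oxidation of a para-hydroquinone to the quinone by a mild oxidant that leaves the ring A monophenol alone. Near-neutral conditions and a short contact time guard against tautomerisation through C3–H.

## Compound list

1 | 3-hydroxy-4,5-dimethoxybenzaldehyde | COc1cc(C=O)cc(O)c1OC | starting material
2 | 2-bromo-3-hydroxy-4,5-dimethoxybenzaldehyde | COc1cc(C=O)c(Br)c(O)c1OC | intermediate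
3 | 3-(benzyloxy)-2-bromo-4,5-dimethoxybenzaldehyde | COc1cc(C=O)c(Br)c(OCc2ccccc2)c1OC | intermediate
4 | [3-(benzyloxy)-2-bromo-4,5-dimethoxyphenyl]methanol | COc1cc(CO)c(Br)c(OCc2ccccc2)c1OC | intermediate
5 | 3-(benzyloxy)-2-bromo-1-(bromomethyl)-4,5-dimethoxybenzene | COc1cc(CBr)c(Br)c(OCc2ccccc2)c1OC | intermediate
6 | 2,3-dimethoxyphenol | COc1cccc(O)c1OC | starting material
7 | 2,3-dimethoxy-1,4-benzoquinone | COC1=C(OC)C(=O)C=CC1=O | intermediate
8 | 2,3-dimethoxybenzene-1,4-diol | COc1c(O)ccc(O)c1OC | intermediate
9 | 1,4-bis(benzyloxy)-2,3-dimethoxybenzene | COc1c(OCc2ccccc2)ccc(OCc2ccccc2)c1OC | intermediate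
10 | 1,4-bis(benzyloxy)-5-bromo-2,3-dimethoxybenzene | COc1c(OCc2ccccc2)cc(Br)c(OCc2ccccc2)c1OC | intermediate
11 | diethyl malonate | CCOC(=O)CC(=O)OCC | starting material
12 | diethyl 2-[2,5-bis(benzyloxy)-3,4-dimethoxyphenyl]propanedioate | CCOC(=O)C(C(=O)OCC)c1cc(OCc2ccccc2)c(OC)c(OC)c1OCc1ccccc1 | intermediate
13 | diethyl 2-{[3-(benzyloxy)-2-bromo-4,5-dimethoxyphenyl]methyl}-2-[2,5-bis(benzyloxy)-3,4-dimethoxyphenyl]propanedioate | CCOC(=O)C(Cc1cc(OC)c(OC)c(OCc2ccccc2)c1Br)(C(=O)OCC)c1cc(OCc2ccccc2)c(OC)c(OC)c1OCc1ccccc1 | intermediate
14 | 2-{[3-(benzyloxy)-2-bromo-4,5-dimethoxyphenyl]methyl}-2-[2,5-bis(benzyloxy)-3,4-dimethoxyphenyl]propane-1,3-diol | OCC(CO)(Cc1cc(OC)c(OC)c(OCc2ccccc2)c1Br)c1cc(OCc2ccccc2)c(OC)c(OC)c1OCc1ccccc1 | intermediate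
15 | [(3S)-8-(benzyloxy)-3-[2,5-bis(benzyloxy)-3,4-dimethoxyphenyl]-6,7-dimethoxy-3,4-dihydro-2H-chromen-3-yl]methanol | COc1c(OC)c(OCc2ccccc2)cc([C@@]3(CO)COc4c(cc(OC)c(OC)c4OCc5ccccc5)C3)c1OCc6ccccc6 | intermediate
16 | (3R)-8-(benzyloxy)-3-[2,5-bis(benzyloxy)-3,4-dimethoxyphenyl]-6,7-dimethoxy-3,4-dihydro-2H-chromene-3-carbaldehyde | COc1c(OC)c(OCc2ccccc2)cc([C@@]3(C=O)COc4c(cc(OC)c(OC)c4OCc5ccccc5)C3)c1OCc6ccccc6 | intermediate
17 | (3S)-8-(benzyloxy)-3-[2,5-bis(benzyloxy)-3,4-dimethoxyphenyl]-6,7-dimethoxy-3,4-dihydro-2H-chromene | COc1c(OC)c(OCc2ccccc2)cc([C@H]3COc4c(cc(OC)c(OC)c4OCc5ccccc5)C3)c1OCc6ccccc6 | intermediate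
18 | 2-[(3S)-8-hydroxy-6,7-dimethoxy-3,4-dihydro-2H-chromen-3-yl]-5,6-dimethoxybenzene-1,4-diol | COc1c(OC)c(O)cc([C@H]2COc3c(cc(OC)c(OC)c3O)C2)c1O | intermediate
19 | 5-[(3S)-8-hydroxy-6,7-dimethoxy-3,4-dihydro-2H-chromen-3-yl]-2,3-dimethoxycyclohexa-2,5-diene-1,4-dione | COC1=C(OC)C(=O)C([C@H]2COc3c(cc(OC)c(OC)c3O)C2)=CC1=O | target

## Step count and risks

Total: 15 steps. Longest linear sequence: 11 steps (steps 5–15 from 6; the ring A branch, steps 1–4 and 9–15 from 1, is equally long).

**Key step (step 11).** The most likely failure is sluggish activation of the C–Br bond, because the bromide lies between the C8 benzyloxy group and the benzylic CH2 on an electron-rich ring. At the higher temperature this then forces, hydrodebromination and a less selective cyclisation would compete. The diamine may also discriminate poorly between ring B and the spectator arm. The fallback separates the enantioselection from the ring closure. It sets out from diol 14. Lipase-catalysed monoacetylation (Candida antarctica lipase B, vinyl acetate, toluene; hydrolysis of the diacetate with the same enzyme if the opposite sense is found) should give (2S)-2-{[3-(benzyloxy)-2-bromo-4,5-dimethoxyphenyl]methyl}-2-[2,5-bis(benzyloxy)-3,4-dimethoxyphenyl]-3-hydroxypropyl acetate F1. Silylation of the free hydroxyl (t-BuPh2SiCl, imidazole, DMF) gives (2R)-2-{[3-(benzyloxy)-2-bromo-4,5-dimethoxyphenyl]methyl}-2-[2,5-bis(benzyloxy)-3,4-dimethoxyphenyl]-3-[(tert-butyldiphenylsilyl)oxy]propyl acetate F2. K2CO3 in MeOH removes the acetate to give (2R)-2-{[3-(benzyloxy)-2-bromo-4,5-dimethoxyphenyl]methyl}-2-[2,5-bis(benzyloxy)-3,4-dimethoxyphenyl]-3-[(tert-butyldiphenylsilyl)oxy]propan-1-ol F3. The liberated arm is then cyclised without a chiral ligand by palladium-catalysed C–O coupling (Pd2(dba)3, a di-tert-butylbiarylphosphine, Cs2CO3, toluene, 80 °C). Zerovalent palladium inserts into hindered electron-rich aryl bromides more readily than copper does. This gives (3R)-8-(benzyloxy)-3-[2,5-bis(benzyloxy)-3,4-dimethoxyphenyl]-3-{[(tert-butyldiphenylsilyl)oxy]methyl}-6,7-dimethoxy-3,4-dihydro-2H-chromene F4, and Bu4NF in THF returns to the route at 15. The bulky silyl group is installed before the ring closure so that base cannot scramble the two arms by 1,3-acyl migration.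

**Step 13 (decarbonylation).** The most likely failure is β-hydride elimination from the tertiary alkylrhodium intermediate towards C4 or C2, which gives chromenes. Reversible elimination and re-addition could also cost part of the configuration. The hindered neopentyl aldehyde may force a temperature at which these pathways grow. The fallback gives up retention and sets C3 afresh by catalyst control. It sets out from aldehyde 16. Pinnick oxidation (NaClO2, NaH2PO4, 2-methyl-2-butene, t-BuOH/H2O) gives (3R)-8-(benzyloxy)-3-[2,5-bis(benzyloxy)-3,4-dimethoxyphenyl]-6,7-dimethoxy-3,4-dihydro-2H-chromene-3-carboxylic acid F5. Oxidative decarboxylation (Pb(OAc)4, Cu(OAc)2, pyridine, benzene, 80 °C) should give mainly the conjugated alkene 8-(benzyloxy)-3-[2,5-bis(benzyloxy)-3,4-dimethoxyphenyl]-6,7-dimethoxy-2H-chromene F6. Asymmetric hydrogenation of this isoflav-3-ene with an iridium phosphine–oxazoline complex, [Ir(cod)(P,N)]BArF under H2 in CH2Cl2 (monovalent iridium precatalyst; homogeneous, so the benzyl ethers stay), comes back to the route at 17. On this path step 11 need not be enantioselective.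

**Step 1 (bromination).** The most likely failure is attack at C6, which is para to the hydroxyl and ortho to the C5 methoxy group, or double bromination. Either would put the halogen at the future C5 instead of C8a. The fallback fixes the site by directed ortho-metalation and sets out from 1. Carbamoylation (Et2NCOCl, K2CO3, MeCN) gives 5-formyl-2,3-dimethoxyphenyl diethylcarbamate F7. The aldehyde is masked in the flask as its α-amino alkoxide (LiN(Me)CH2CH2NMe2, THF, −20 °C). Lithiation with s-BuLi at −78 °C should occur at the carbon between the carbamate and the masked formyl group, and trapping with BrCF2CF2Br and aqueous work-up gives 2-bromo-3-formyl-5,6-dimethoxyphenyl diethylcarbamate F8. LiAlH4 in THF at 0 °C cleaves the carbamate and reduces the aldehyde to 2-bromo-3-(hydroxymethyl)-5,6-dimethoxyphenol F9. Selective benzylation of the phenol (BnBr, K2CO3, acetone) comes back to the route at 4.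

**Step 8 (malonate arylation).** The most likely failure is slow oxidative addition to the very electron-rich bromide next to a benzyloxy group, with hydrodebromination taking over. The fallback changes the halide and the metal and sets out from 9. Iodination (N-iodosuccinimide, CF3CO2H cat., MeCN) gives 1,4-bis(benzyloxy)-5-iodo-2,3-dimethoxybenzene F10. A Hurtley-type copper enolate coupling with 11 (CuI, 2-picolinic acid, Cs2CO3, 1,4-dioxane, rt → 50 °C) comes back to the route at 12.

## Further compounds

F1 | step 11 | (2S)-2-{[3-(benzyloxy)-2-bromo-4,5-dimethoxyphenyl]methyl}-2-[2,5-bis(benzyloxy)-3,4-dimethoxyphenyl]-3-hydroxypropyl acetate | COc1c(OC)c(OCc2ccccc2)cc([C@@](Cc3cc(OC)c(OC)c(OCc4ccccc4)c3Br)(CO)COC(C)=O)c1OCc5ccccc5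
F2 | step 11 | (2R)-2-{[3-(benzyloxy)-2-bromo-4,5-dimethoxyphenyl]methyl}-2-[2,5-bis(benzyloxy)-3,4-dimethoxyphenyl]-3-[(tert-butyldiphenylsilyl)oxy]propyl acetate | COc1c(OC)c(OCc2ccccc2)cc([C@@](Cc3cc(OC)c(OC)c(OCc4ccccc4)c3Br)(CO[Si](c4ccccc4)(c4ccccc4)C(C)(C)C)COC(C)=O)c1OCc5ccccc5
F3 | step 11 | (2R)-2-{[3-(benzyloxy)-2-bromo-4,5-dimethoxyphenyl]methyl}-2-[2,5-bis(benzyloxy)-3,4-dimethoxyphenyl]-3-[(tert-butyldiphenylsilyl)oxy]propan-1-ol | COc1c(OC)c(OCc2ccccc2)cc([C@@](Cc3cc(OC)c(OC)c(OCc4ccccc4)c3Br)(CO[Si](c4ccccc4)(c4ccccc4)C(C)(C)C)CO)c1OCc5ccccc5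
F4 | step 11 | (3R)-8-(benzyloxy)-3-[2,5-bis(benzyloxy)-3,4-dimethoxyphenyl]-3-{[(tert-butyldiphenylsilyl)oxy]methyl}-6,7-dimethoxy-3,4-dihydro-2H-chromene | COc1c(OC)c(OCc2ccccc2)cc([C@@]3(CO[Si](c4ccccc4)(c4ccccc4)C(C)(C)C)COc4c(cc(OC)c(OC)c4OCc5ccccc5)C3)c1OCc6ccccc6
F5 | step 13 | (3R)-8-(benzyloxy)-3-[2,5-bis(benzyloxy)-3,4-dimethoxyphenyl]-6,7-dimethoxy-3,4-dihydro-2H-chromene-3-carboxylic acid | COc1c(OC)c(OCc2ccccc2)cc([C@@]3(C(=O)O)COc4c(cc(OC)c(OC)c4OCc5ccccc5)C3)c1OCc6ccccc6
F6 | step 13 | 8-(benzyloxy)-3-[2,5-bis(benzyloxy)-3,4-dimethoxyphenyl]-6,7-dimethoxy-2H-chromene | COc1c(OC)c(OCc2ccccc2)cc(C3=Cc4cc(OC)c(OC)c(OCc5ccccc5)c4OC3)c1OCc6ccccc6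
F7 | step 1 | 5-formyl-2,3-dimethoxyphenyl diethylcarbamate | CCN(CC)C(=O)Oc1cc(C=O)cc(OC)c1OC
F8 | step 1 | 2-bromo-3-formyl-5,6-dimethoxyphenyl diethylcarbamate | CCN(CC)C(=O)Oc1c(Br)c(C=O)cc(OC)c1OC
F9 | step 1 | 2-bromo-3-(hydroxymethyl)-5,6-dimethoxyphenol | OCc1cc(OC)c(OC)c(O)c1Br
F10 | step 8 | 1,4-bis(benzyloxy)-5-iodo-2,3-dimethoxybenzene | COc1c(OCc2ccccc2)cc(I)c(OCc2ccccc2)c1OC
A1 | alternative 1 | (6aS,11aS)-4-(benzyloxy)-2,3,9,10-tetramethoxy-6a,11a-dihydro-6H-benzofuro[3,2-c]chromen-8-ol | COc1c(OC)c2c(cc1O)[C@H]3COc4c(cc(OC)c(OC)c4OCc5ccccc5)[C@H]3O2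
A2 | alternative 1 | 8-(benzyloxy)-6,7-dimethoxy-2H-chromene | COc1cc2c(OCC=C2)c(OCc3ccccc3)c1OC
A3 | alternative 2 | 2-{(1S)-2-[3-(benzyloxy)-4,5-dimethoxy-2-(methoxymethoxy)phenyl]-1-[2,5-bis(benzyloxy)-3,4-dimethoxyphenyl]ethyl}-4,4,5,5-tetramethyl-1,3,2-dioxaborolane | COc1c(OC)c(OCc2ccccc2)cc([C@H](Cc4cc(OC)c(OC)c(OCc5ccccc5)c4OCOC)B6OC(C)(C)C(C)(C)O6)c1OCc3ccccc3
A4 | alternative 2 | [2,5-bis(benzyloxy)-3,4-dimethoxyphenyl]magnesium bromide | COc1c(OC)c(OCc2ccccc2)cc([Mg]Br)c1OCc1ccccc1
A5 | alternative 2 | 3-(benzyloxy)-1-bromo-4,5-dimethoxy-2-(methoxymethoxy)benzene | COCOc1c(Br)cc(OC)c(OC)c1OCc1ccccc1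
A6 | alternative 2 | 4,4,5,5-tetramethyl-2-vinyl-1,3,2-dioxaborolane | C=CB1OC(C)(C)C(C)(C)O1
A7 | alternative 3 | (3S)-8-(benzyloxy)-3-[2,5-bis(benzyloxy)-3,4-dimethoxyphenyl]-6,7-dimethoxychroman-2-ol (mixture of anomers) | COc1c(OC)c(OCc2ccccc2)cc([C@H]3C(O)Oc4c(cc(OC)c(OC)c4OCc5ccccc5)C3)c1OCc6ccccc6
A8 | alternative 3 | 2-(benzyloxy)-3,4-dimethoxy-6-[(4-methylbenzenesulfonyl)methyl]phenol | COc1cc(CS(=O)(=O)c2ccc(C)cc2)c(O)c(OCc2ccccc2)c1OC
A9 | alternative 3 | 2-[2,5-bis(benzyloxy)-3,4-dimethoxyphenyl]acetaldehyde | O=CCc1cc(OCc2ccccc2)c(OC)c(OC)c1OCc1ccccc1
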